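(The data are simulated from invented constants; scatter was added.)

The reading is taken at one moment, when the east flask has converted 20 % of its substrate, and the concentration that counts then is the partner still left.

common to all: substrate 0.050 M; free catalyst 0.1 mol%

|  | partner | remark |
|---|---|---|
| east | 0.50 equiv | the very flask that is asked about, followed so far |
| south | 0.75 equiv | run made earlier |
| flask | 0.500 equiv |  |

| run | time / min | product / % |
|---|---|---|
| east | 2.00 | 1.0 |
| east | 6.00 | 2.4 |
| east | 12.0 | 6.2 |
| east | 15.0 | 7.4 |
| east | 25.0 | 11.4 |
| south | 4.00 | 2.9 |
| south | 8.00 | 5.5 |
| south | 15.0 | 10.3 |
| south | 25.0 | 16.6 |
| south | 50.0 | 28.2 |

(standard deviation of a reading: 0.3 percentage points)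

- apparent order in free catalyst when 20 % of the substrate are converted (percent change of the rate of making product for one percent more free catalyst charged)
- apparent order in partner when 20 % of the substrate are converted (percent change of the rate of making product for one percent more partner charged)

On the fastest rung, at the east flask's mean rate over 25.0 min, product equal to the catalyst charge appears in 0.219 min, so the catalyst forms turn over many times before the first reading. The next rung is the mark, about 43.9 min away at that rate, sooner than the 110 min that the partner charge, the limiting reagent, represents.

At 15.0 min, the south flask holds 1.39 times the east product for 1.50 times the partner, so this reckoning takes the rate as first order in partner. Counted by product, partner gives 1.67: the lever, charged partner over partner left at the mark.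

The slowest rung is a quiet loss. In the south flask, the rate per partner left by that count keeps a share of 0.897 from the middle of its early readings to the middle of its last two, a rough reading. Taking that share over to the east flask gives this reckoning:

order in partner = lever / share kept = 1.86

order in catalyst = 1.11 (a guess, since no run changes the catalyst charge)

The forecast gives 1.05 for catalyst, on the ground that “All catalyst species scale with the charge”, and 1.6 for partner, the same lever multiplied by an order of about 0.95 where this reckoning divides by the share kept; both values stand lower than this reckoning's.

The east flask gives 1.2 and 1.9.

    partner + free catalyst ⇌ catalyst intermediate A (K = 20.0 M⁻¹, k = 14000 M⁻¹ h⁻¹)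
    substrate + catalyst intermediate A → catalyst intermediate B (k = 3.90 × 10⁵ M⁻¹ h⁻¹)
    catalyst intermediate B → free catalyst + product (k = 6200 h⁻¹)
    partner → decomposed reagent (k = 0.170 h⁻¹)

Part of the reason for both orders is the step from partner to decomposed reagent. At the start, the forward step to catalyst intermediate A uses partner 4.1 times as fast as that decomposition. The same flask run without the decomposition step has 1.21 times the rate at the mark and an order in catalyst of 1.0. Its partner is then counted by product, so its lever is 1.67, and its order in partner is 1.6.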